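All constants come from no measurement, and the outcome is calculated.

The reagent in this flask can react with either of two intermediates of one catalyst, and the target depends on how it divides between them.

    second substrate + free catalyst ⇌ catalyst intermediate B (K1 = 8.0 M⁻¹, k1 = 5.23 M⁻¹ min⁻¹)
    starting material + free catalyst ⇌ catalyst intermediate A (K2 = 0.790 M⁻¹, k2 = 185 M⁻¹ min⁻¹)
    second substrate + protic impurity → quenched substrate (k3 = 0.0831 M⁻¹ min⁻¹)
    reagent + catalyst intermediate B → free catalyst + second product (k4 = 9.80 M⁻¹ min⁻¹)
    reagent + catalyst intermediate A → free catalyst + target (k5 = 1.07 M⁻¹ min⁻¹)

starting material 0.50 M; second substrate 2.00 equiv; reagent 0.950 equiv; protic impurity 0.100 M; free catalyst 1 mol%; time 40 h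

- why nothing more happens at 40 h, or that something still does (forward and back rates have come level / all of the starting material has reacted / no working catalyst is left / the reagent has run out first / it is still moving)
- share of the starting material used up at 40 h
- target at 40 h, in percent of the starting material charged
- amount of target if the flask were left three thousand times as long, in percent of the starting material charged

- the reaction counts as stopped when no species that holds the starting material changes by six tenths of a point or more over the second half of the time
- run time (flask): 40 h

In this flask, second substrate starts at 1.00 M and reagent at 0.475 M. Each reagent molecule that makes second product consumes one second substrate, and each molecule of protic impurity consumes another. The budget therefore comes first: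

surplus = 1.00 M − 0.100 M − 0.475 M = 0.425 M

This surplus is the second substrate left once impurity and reagent have each taken their full charge from it. Here the reagent is the limiting reagent, being less than the 0.900 M of second substrate open to it. Even at the surplus level, the impurity has a half-life of about 19.6 min, much shorter than the 40 h allowed, so its full charge can be counted.

The target is then a small correction, reckoned from the selectivity factor r, the rate into target over the rate into second product. Intermediate A falls back at 234 min⁻¹, much faster than reagent takes it at 0.508 min⁻¹, so it stays at equilibrium. Intermediate B is taken to be made as fast as it leaves, by falling back at 0.654 min⁻¹ and by reagent at 4.65 min⁻¹ at the start. With c(second substrate) at its charge, then at the surplus with c(reagent) near zero: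

r at the start = 0.0438

r at the end = 0.0127

c(target) ≈ mean r × 0.475 M = 0.0134 M, or 2.68% of the starting material

This reckoning expects the reagent to give out first, and waiting to add no target. Conversion should stand slightly above the target, by what intermediate A holds.

The forecast says that the reagent has run out first, with 3.1% conversion, and puts the target at 3% both at 40 h and on long waiting, slightly above this reckoning, with the words “Reagent is the limit, so waiting adds nothing”.

In the simulation the reagent has run out first, with 3.12% conversion, 3.04% target at 40 h and 3.04% target on long waiting.

In this flask, half of that conversion stands at 0.350 h, much earlier than the 40 h allowed. By 40.0 h reagent is down to 0% of its charge, while second substrate holds 44% of its own, close to the surplus plus the target, 0.440 M. The neighbour charged with 0.800 equiv of second substrate has a surplus of −0.175 M, and there second substrate stands at 0% of its charge. With 1.5% of its reagent and 13% of its impurity still present, the reagent and impurity actually used in that neighbour exceed its second substrate charge by 30.9% of the starting material, and that neighbour holds 30.9% target.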